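**Retrosynthetic overview**
- Cut the C(=O)–CH2 bond. The target comes from an anti-Markovnikov intermolecular hydroacylation of 2,6-diprenyl-4-vinylphenol with unprotected 2,4,6-trihydroxybenzaldehyde (the new step). This avoids the chalcone level, so there is no flavanone trap, no C=C reduction next to the prenyl groups, and no protecting group.
- Cut the aryl–vinyl bond. The vinylphenol comes from Suzuki vinylation of 4-iodo-2,6-diprenylphenol.
- Cut both aryl–prenyl bonds. The iodide comes from double ortho-C-prenylation of 4-iodophenol with prenyl bromide.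
- Rings: none is formed. Both benzene rings are bought (B ring as 4-iodophenol, A ring as phloroglucinaldehyde).

Assumption: the target has no stereocentre and no E/Z-stereogenic alkene (each prenyl C=C ends in two methyl groups). It is therefore achiral, "single enantiomer" does not apply, and no stereocontrol is needed.

Step 1
Reactants: 1 4-iodophenol; 2 prenyl bromide (1-bromo-3-methylbut-2-ene, 2.5 equiv)
Product: 4 4-iodo-2,6-bis(3-methylbut-2-en-1-yl)phenol, via 4-iodo-2-prenylphenol 3 (not isolated)
Conditions: KOH (2.5 equiv), H2O, vigorous stirring, 0 °C → rt, 24 h; SiO2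
Reagents that add atoms: prenyl bromide (2), CC(C)=CCBr
Why: Ambident-phenoxide ortho-C-alkylation (SN2 at the allylic bromide, then rearomatising tautomerisation): water hydrogen-bonds the phenoxide oxygen and steers attack to ring carbon, iodine blocks the para position, and two rounds give the o,o'-diprenylphenol, a reaction type established for p-halophenols.

Step 2
Reactants: 4 4-iodo-2,6-bis(3-methylbut-2-en-1-yl)phenol; 5 vinylboronic acid pinacol ester (1.3 equiv)
Product: 6 2,6-bis(3-methylbut-2-en-1-yl)-4-vinylphenol
Conditions: PdCl2(dppf)·CH2Cl2 (3 mol %), K2CO3 (2.5 equiv), 1,4-dioxane/H2O 4:1, 80 °C, 3 h, Ar; store cold and dark, use promptly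
Reagents that add atoms: vinylboronic acid pinacol ester (5), C=CB1OC(C)(C)C(C)(C)O1
Why: Suzuki–Miyaura coupling: the C–I bond is the only site for oxidative addition, the hindered free phenol and the trisubstituted prenyl olefins are inert to Pd(0)/aqueous carbonate, and transmetalation followed by reductive elimination places the vinyl group para to OH.

Step 3
Reactants: 6 2,6-bis(3-methylbut-2-en-1-yl)-4-vinylphenol; 7 2,4,6-trihydroxybenzaldehyde (1.2 equiv)
Product: 8 4,2',4',6'-tetrahydroxy-3,5-diprenyldihydrochalcone
Conditions: [Rh(cod)(OMe)]2 (2.5 mol %), Cy2PCH2PCy2 (dcpm, 5.5 mol %), degassed 2-MeTHF (0.5 M), 65 °C, 16 h, Ar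
Reagents that add atoms: none
Why: Proposed new method: linear-selective, chelation-assisted Rh(I) intermolecular hydroacylation of an unprotected 4-vinylphenol by an unprotected 2,6-dihydroxybenzaldehyde; Rh–OMe is protonated only by the more acidic A-ring hydroxyls (pKa about 7–8, against about 10.5 for the hindered B-ring phenol) and, after proton shuffling, sits as the 2-formylphenoxide chelate; oxidative addition of the adjacent aldehyde C–H gives a five-membered O,C-chelated acyl–Rh(III)–H that resists decarbonylation, since CO extrusion would contract the chelate to four members; the monosubstituted vinyl group binds and inserts reversibly into Rh–H while the trisubstituted prenyl alkenes do not compete; turnover-limiting C–C reductive elimination is faster from the primary 2-arylethyl–Rh than from the secondary benzyl–Rh, which clashes with the di-ortho-oxygenated aroyl group and the bulky small-bite-angle diphosphine and is further destabilised by the electron-rich aryl ring (Curtin–Hammett control), so the C(=O)–CH2 bond forms in the anti-Markovnikov sense with full atom economy, and proton exchange with fresh 7 releases 8; the closest known reaction type is Rh-catalysed hydroacylation of unactivated 1-alkenes, dienes and strained alkenes with salicylaldehydes, which to my knowledge has not been shown for vinylphenols, for linear-selective coupling of vinylarenes that carry further olefins, or for free phloroglucinaldehyde.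

**Compound list**
1 | 4-iodophenol | Oc1ccc(I)cc1 | starting material
2 | prenyl bromide (1-bromo-3-methylbut-2-ene) | CC(C)=CCBr | starting material
3 | 4-iodo-2-(3-methylbut-2-en-1-yl)phenol (4-iodo-2-prenylphenol, not isolated) | CC(C)=CCc1cc(I)ccc1O | intermediate
4 | 4-iodo-2,6-bis(3-methylbut-2-en-1-yl)phenol | CC(C)=CCc1cc(I)cc(CC=C(C)C)c1O | intermediate
5 | vinylboronic acid pinacol ester (2-ethenyl-4,4,5,5-tetramethyl-1,3,2-dioxaborolane) | C=CB1OC(C)(C)C(C)(C)O1 | starting material
6 | 2,6-bis(3-methylbut-2-en-1-yl)-4-vinylphenol | C=Cc1cc(CC=C(C)C)c(O)c(CC=C(C)C)c1 | intermediate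
7 | 2,4,6-trihydroxybenzaldehyde (phloroglucinaldehyde) | O=Cc1c(O)cc(O)cc1O | starting material
8 | 4,2',4',6'-tetrahydroxy-3,5-diprenyldihydrochalcone, i.e. 3-[4-hydroxy-3,5-bis(3-methylbut-2-en-1-yl)phenyl]-1-(2,4,6-trihydroxyphenyl)propan-1-one (achiral) | CC(C)=CCc1cc(CCC(=O)c2c(O)cc(O)cc2O)cc(CC=C(C)C)c1O | target

**Total step count:** 3.
**Longest linear sequence:** 3 (1 → 4 → 6 → 8).

**Three steps most likely to fail**

**1. Step 3 (the proposed new step).**
- Risks: formation of the branched α-aryl ketone, decarbonylation of 7 to phloroglucinol, Rh–H isomerisation of the prenyl groups into conjugation, and oligomerisation of 6.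
- The fallback uses known chemistry, a redox-neutral Heck arylation of an allylic alcohol in place of C–H activation. It sets out from 7, uses iodide 4 as partner, and comes back at 8.
- Compound 7 is fully protected (MOMCl, i-Pr2NEt, then NaH/MOMCl, DMF) to 2,4,6-tris(methoxymethoxy)benzaldehyde F1.
- Vinylmagnesium bromide (THF, −78 → 0 °C) then gives racemic 1-[2,4,6-tris(methoxymethoxy)phenyl]prop-2-en-1-ol F2. Its stereocentre is erased in the next operation.
- Jeffery-type Heck arylation with 4 (Pd(OAc)2, n-Bu4NCl, NaHCO3, DMF, 60 °C) follows. It runs by carbopalladation at the terminal carbon, β-hydride elimination towards the carbinol C–H, and enol-to-ketone tautomerisation.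
- The Heck product is 3-[4-hydroxy-3,5-bis(3-methylbut-2-en-1-yl)phenyl]-1-[2,4,6-tris(methoxymethoxy)phenyl]propan-1-one F3.
- Brief treatment with dilute HCl in MeOH at 40 °C, stopped before any chroman forms, gives 8.

**2. Step 1.**
- Risks: O-prenyl ethers, incomplete second alkylation, and chroman by-products. A modest yield (about 35–45 %) and a demanding separation are expected.
- The fallback replaces direct C-alkylation with regiospecific [3,3] rearrangements. It sets out from 1, passes through 3, and comes back at 4.
- Compound 1 is O-alkylated with 3-chloro-3-methylbut-1-yne (cat. CuCl2, DBU, MeCN, 0 °C) to 1-iodo-4-[(2-methylbut-3-yn-2-yl)oxy]benzene F4.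
- Lindlar semihydrogenation (H2, quinoline, EtOAc) gives 1-iodo-4-[(2-methylbut-3-en-2-yl)oxy]benzene F5.
- Aromatic Claisen rearrangement (PhNEt2, 130 °C) delivers 3.
- The same three operations on 3 give first 4-iodo-1-[(2-methylbut-3-yn-2-yl)oxy]-2-(3-methylbut-2-en-1-yl)benzene F6.
- They then give 4-iodo-1-[(2-methylbut-3-en-2-yl)oxy]-2-(3-methylbut-2-en-1-yl)benzene F7.
- Claisen shift of F7 into the only free ortho position gives 4.

**3. Step 2.**
- Risks: a competing Heck pathway on the vinyl boronate or on product 6 (stilbene formation), and polymerisation of 6 during isolation.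
- The fallback builds the vinyl group by loss of CO2 instead of by cross-coupling with a vinyl metal. It sets out from 4 and comes back at 6.
- Mizoroki–Heck reaction of 4 with acrylic acid (Pd(OAc)2, P(o-tol)3, K2CO3, DMF, 90 °C, acidic work-up) gives (E)-3-[4-hydroxy-3,5-bis(3-methylbut-2-en-1-yl)phenyl]prop-2-enoic acid (artepillin C) F8.
- F8 undergoes the known thermal decarboxylation of 4-hydroxycinnamic acids through the quinone-methide tautomer (DMF, cat. DBU, 140 °C). This gives 6, which can be carried on as a solution.

**Further compounds**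
F1 | step 3 | 2,4,6-tris(methoxymethoxy)benzaldehyde | COCOc1cc(OCOC)c(C=O)c(OCOC)c1
F2 | step 3 | 1-[2,4,6-tris(methoxymethoxy)phenyl]prop-2-en-1-ol (racemic) | C=CC(O)c1c(OCOC)cc(OCOC)cc1OCOC
F3 | step 3 | 3-[4-hydroxy-3,5-bis(3-methylbut-2-en-1-yl)phenyl]-1-[2,4,6-tris(methoxymethoxy)phenyl]propan-1-one | CC(C)=CCc1cc(CCC(=O)c2c(OCOC)cc(OCOC)cc2OCOC)cc(CC=C(C)C)c1O
F4 | step 1 | 1-iodo-4-[(2-methylbut-3-yn-2-yl)oxy]benzene | C#CC(C)(C)Oc1ccc(I)cc1
F5 | step 1 | 1-iodo-4-[(2-methylbut-3-en-2-yl)oxy]benzene | C=CC(C)(C)Oc1ccc(I)cc1
F6 | step 1 | 4-iodo-1-[(2-methylbut-3-yn-2-yl)oxy]-2-(3-methylbut-2-en-1-yl)benzene | C#CC(C)(C)Oc1ccc(I)cc1CC=C(C)C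
F7 | step 1 | 4-iodo-1-[(2-methylbut-3-en-2-yl)oxy]-2-(3-methylbut-2-en-1-yl)benzene | C=CC(C)(C)Oc1ccc(I)cc1CC=C(C)C
F8 | step 2 | (E)-3-[4-hydroxy-3,5-bis(3-methylbut-2-en-1-yl)phenyl]prop-2-enoic acid (artepillin C) | CC(C)=CCc1cc(/C=C/C(=O)O)cc(CC=C(C)C)c1O
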